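A small charge of substrate, 0.070 M, can go in at once or slowly, and in a repeat the thing I would watch is c(substrate) while it goes in, so I count its lifetime first.

| flask | substrate | coupling partner | remark | time |
|---|---|---|---|---|
| delta | 0.070 M | 0.28 M | run made earlier |  |
| zeta | 0.070 M | 0.14 M | run made earlier |  |
| gamma | 0.070 M | 0.56 M | run made earlier |  |
| red | 0.070 M | 0.280 M (fed, over 6.0 min) | all else is in the flask from the start; the feed brings no volume worth counting | 8.0 min |
| amber | 0.070 M | 0.280 M | everything together at the start | 8.0 min |
| teal | 0.070 M (fed, over 6.0 min) | 0.280 M | all else is in the flask from the start; the feed brings no volume worth counting | 8.0 min |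
| grey | 0.070 M | 0.280 M (in portions, 5, over 6.0 min) | first portion at the start, last at 6.0 min | 8.0 min |
| green | 0.070 M (fed, over 1.5 min) | 0.280 M | all else is in the flask from the start; the feed brings no volume worth counting | 8.0 min |

- delta (time / min: target / %, substrate / %): 0.833: 54.7, 8.2; 1.50: 62.9, 3.1; 2.50: 67.8, 0.7; 3.00: 68.6, 0.8; 4.00: 70.0, 0.8; 5.00: 70.2, 0.5
- zeta (time / min: target / %, substrate / %): 0.500: 41.7, 17.8; 1.50: 58.5, 3.4; 3.00: 63.7, 1.3; 4.00: 63.8, 0; 6.00: 65.0, 0.1; 8.00: 64.4, 0.4
- gamma (time / min: target / %, substrate / %): 0.500: 46.3, 15.4; 1.50: 65.4, 4.0; 3.00: 71.2, 0.5; 4.00: 72.7, 0.2; 6.00: 72.6, 0; 8.00: 73.6, 0.6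

(readings scatter by 0.5 percentage points)

- the flask that comes out highest in amount of target, in percent of the substrate charged, or "all alike" when all lie within 1.5 percentage points (red / amber / teal / grey / green / all alike)
- target at the end, in percent of the substrate charged, red
- target at the end, in percent of the substrate charged, amber
- target at the end, in percent of the substrate charged, teal
- target at the end, in percent of the substrate charged, grey
- target at the end, in percent of the substrate charged, green

- a species is counted by the substrate in it: one self-condensation product or side product or idle adduct counts as two
- amounts and yields of target count idle adduct too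
- what may be going on: coupling partner + tight pair -> target; substrate + target <-> idle adduct; 2 substrate -> self-condensation product; substrate + tight pair -> side product; tight pair <-> loose pair; substrate <-> tight pair; coupling partner + loose pair -> isomer of the product
- in an amount of target, one idle adduct counts as one target

The first reading of the delta run, 8.2% left at 0.833 min, gives a first-order lifetime of 0.333 min. At 0.500 min, the zeta and gamma runs differ by 2.4 percentage points of substrate while coupling partner differs by a factor of 4.00, so I take the substrate's own step as the rate-limiting step. The later delta readings, from 8.2% to 3.1% at 1.50 min, give a second way and a lifetime of 0.686 min, about twice the first, so one way cheats. It is the later one: after 1.50 min target still gains 7.3 points, more than the free substrate reading of 3.1%, so I read a store in idle adduct as refilling the free substrate and stretching the later lifetime, and I keep the first.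

Doubling partner from delta to gamma leaves, by my extrapolation, a loss floor of 23.0%, with 6.8 points on top in delta, and I read the floor as self-condensation product. Weighted by what reacts, a first-order batch decay stands on average at the charge over 2, whereas I take a steady feed to hold c(substrate) near the charge times lifetime over feed time. This gives teal a feed ratio of 30.2, that is, the rate at which substrate goes to tight pair over the rate at which it goes to self-condensation product during a steady feed. Green, on its shorter feed, gets 7.54. The self-condensation shares are then 3.21% in teal and 11.7% in green, so I commit to 90.0% of target in teal and 81.5% in green, and I reckon nothing for red or grey.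

The forecast names teal as highest, with teal 82% (74% to 92%), green 77% (72% to 84%), amber 70.3% (69% to 71.5%), grey 48% (35% to 60%) and red 40% (25% to 55%), holding that “Feeding substrate keeps its concentration low, suppressing self-condensation and side product”. My teal and green stand above its values.

The flasks give 87.6% in teal, 84.0% in green, 70.6% in amber, 53.7% in grey and 33.0% in red, so teal comes out highest.

coupling partner + tight pair → target (k = 112 L mol⁻¹ s⁻¹); substrate + target ⇌ idle adduct, settled at all times (K = 37.0 L mol⁻¹); 2 substrate → self-condensation product (k = 0.292 L mol⁻¹ s⁻¹); substrate + tight pair → side product (k = 0.147 L mol⁻¹ s⁻¹); tight pair ⇌ loose pair (K = 1.60, k = 1.41 s⁻¹); substrate ⇌ tight pair (K = 0.0160, k = 0.0440 s⁻¹); coupling partner + loose pair → isomer of the product (k = 80.2 L mol⁻¹ s⁻¹) In teal at 3.60 min, the forward rate alone of the step to tight pair, its way back not counted, uses substrate 18 times as fast as self-condensation does, a ratio of that moment which stands below my feed ratio of 30.2 for the whole feed, and teal holds 4.98% of self-condensation product against my 3.21%. Green, with my ratio of 7.54, holds 11.8% against my 11.7%.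

The data were computed with made-up constants; scatter was added.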